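The readings are calculated for substances that don't exist, noise included.

Target and uncatalysed product cannot together hold more than the starting material charged, and in Wednesday's run they already hold 99.8% at 5.00 h, then stay level to 30.0 h, the scatter being 0.3 percentage points.

in all of them: starting material 0.14 M; free enzyme 0.11 mM
- Wednesday's: second substrate 0.70 M (in portions, 4); scavenger 0.070 M; run made earlier; portions every 30 min
- flask: second substrate 0.700 M (in portions, 4); scavenger 0.140 M; the portions of second substrate follow each other after 30 min, the first at the start; time 4.0 d

Wednesday's run (percent of the starting material charged)

| time / h | target / % | uncatalysed product / % |
|---|---|---|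
| 2.50 | 34.4 | 59.0 |
| 4.00 | 35.9 | 63.0 |
| 5.00 | 36.1 | 63.7 |
| 8.00 | 36.3 | 63.6 |
| 12.0 | 36.2 | 64.1 |
| 20.0 | 36.2 | 63.7 |
| 30.0 | 35.7 | 63.5 |

(standard deviation of a reading: 0.3 percentage points)

- the reaction counts as stopped when no species that holds the starting material changes by six tenths of a point or more over the second half of the time
- no earlier run changes the charge of scavenger; that part of a forecast is a guess

1. at 4.0 d, what has stopped the reaction, if anything has (forward and back rates have come level / the second substrate has run out first / all of the starting material has reacted / it is still moving / no working catalyst is left)
2. amount of target at 4.0 d, in percent of the starting material charged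
3. amount of uncatalysed product at 4.0 d, in percent of the starting material charged

So starting material is the limiting reagent in Wednesday's run, and what matters is how two competing routes share it. I fold Wednesday's run into one number, the branching ratio (selectivity factor), the parts of target made per part of uncatalysed product: 0.568, as a reading. I take both routes as first order in starting material, so that concentration cancels and the ratio goes with enzyme over second substrate. The new flask repeats both, so I reckon 36.2% target and 63.8% uncatalysed product, with the starting material consumed.

Is one number enough? Between 2.50 h and 5.00 h Wednesday's readings, with their scatter, rise in a ratio of 0.362, less than the branching ratio, so I treat the number as an average over the whole of that run, which took its second substrate in portions. The new flask repeats those portions. The doubled scavenger is not in the number, and no earlier run changes the charge of scavenger, so that part of my reckoning is a guess.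

The forecast also expects that all of the starting material has reacted, but it differs from me in putting target at 62% and uncatalysed product at 38%, reasoning that “Doubling the scavenger could keep the enzyme working throughout”.

The flask gives this: all of the starting material has reacted, with target at 36.3% and uncatalysed product at 63.7%, a ratio of 0.570 against the reading of 0.568 from Wednesday's run.

    starting material + free enzyme ⇌ first complex (K = 3.50 M⁻¹, k = 3100 M⁻¹ min⁻¹)
    first complex ⇌ loaded enzyme + first product (K = 0.260 M, k = 21.0 min⁻¹)
    second substrate + loaded enzyme ⇌ second complex (K = 2.70 M⁻¹, k = 5300 M⁻¹ min⁻¹)
    second complex → free enzyme + target (k = 75.0 min⁻¹)
    second substrate + first product ⇌ idle adduct, settled at all times (K = 1.10 M⁻¹)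
    scavenger + first product → scavenged by-product (k = 18.0 M⁻¹ min⁻¹)
    starting material + second substrate → uncatalysed product (k = 0.0300 M⁻¹ min⁻¹)

The flask holds a step that the ratio does not show: first complex falls back to starting material and free enzyme, with a backward turnover of 98% of the forward one. This reverse step is the main reason for uncatalysed product at 63.7%, since the run without it stands at 26.1%. In the neighbour flask with free enzyme cut to 4.4 × 10⁻⁵ M, the branching ratio scales to 0.227, which means 18.5% target; computed, that flask gives 17.2%.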